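**Retrosynthetic overview**

1. Target ⇐ desilylation and C9 acetylation of a macrocyclic chlorolactone, itself closed last by an intramolecular chromium-mediated γ-chloroallylation of a C7 aldehyde (C6–C7 bond; forms the ten-membered ring, C6–Cl, the exo-methylene and, by lactonisation, the γ-lactone).
2. Arm C2–C6 ⇐ Nozaki–Hiyama–Kishi coupling (C4–C5) of a C4 enal with 2-bromoacrolein acetal; the enal ⇐ cross-metathesis of the C1 vinyl group.
3. Ring A (11-acetoxy-11-methyl-12-ketone) ⇐ α-ketol ring expansion of a 1-acetylcyclopent-2-en-1-ol: C10 shifts from C12 to the acetyl carbon C11 (five- to six-membered ring).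
4. Cyclopentenone ⇐ α′-aldol (C9–C10) with a C7–C9/C17–C19 aldehyde, after copper-catalysed conjugate addition of a 1-silylvinyl group to 3-methylcyclopentenone (C1).
5. Aldehyde ⇐ catalytic asymmetric Mukaiyama aldol of an α-keto ester (C8–C17). Ring order: cyclopentenone (bought) → ring A by expansion → ten-membered ring → γ-lactone.

Assumption: positions follow briarane numbering (C1 quaternary with Me-15, C2=C3, C4–OAc, C5=C16H2, C6–Cl, C7–O, C8–OH, C9–OAc, C10, C11(OAc)Me-20, C12=O, C13=C14, C17(Me-18)–C19(=O)O); 2-bromo-3,3-dimethoxyprop-1-ene is taken as purchasable; the ligand enantiomers used in steps 1, 6 and 13 are the ones assumed to give the stated configurations.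

**Route**

Step 1
Reactants: 1 3-methylcyclopent-2-en-1-one; 2 ethynyltrimethylsilane
Product: 4 (S)-3-methyl-3-[1-(trimethylsilyl)vinyl]cyclopentan-1-one, via alkenylalane 3 (not isolated)
Conditions: 2, i-Bu2AlH, hexanes, 55 °C; then 1, CuCl2·2H2O (5 mol %), chiral sulfonate-bearing N-heterocyclic carbene ligand (5 mol %), THF, −15 °C
Reagents that add atoms: none
Why: Hydroalumination places aluminium on the silicon-bearing carbon, and NHC–copper-catalysed asymmetric conjugate addition of such α-silylvinylalanes to β-methyl cyclic enones is an established route to quaternary centres; the chiral copper complex sets C1, and the bulky silylvinyl group is kept as a steric control element for step 8.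

Step 2
Reactants: 4 (S)-3-methyl-3-[1-(trimethylsilyl)vinyl]cyclopentan-1-one
Product: 5 (R)-4-methyl-4-[1-(trimethylsilyl)vinyl]cyclopent-2-en-1-one
Conditions: LiN(i-Pr)2, THF, −78 °C; then PhS(Cl)=N-t-Bu, −78 °C
Reagents that add atoms: none
Why: Kinetic deprotonation occurs at the unhindered C13 methylene (C10 is neopentylic) and the enolate is dehydrogenated in one pot by the Mukaiyama sulfinimidoyl chloride; no new stereocentre.

Step 3
Reactants: 6 methyl (E)-3-methoxyprop-2-enoate
Product: 7 methyl 2-hydroxy-3,3-dimethoxypropanoate (racemic)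
Conditions: mCPBA, MeOH, 0 → 25 °C
Reagents that add atoms: mCPBA, O=C(OO)c1cccc(Cl)c1; methanol, CO
Why: Prilezhaev epoxidation of the enol-ether double bond followed by methanolysis at the acetal carbon gives the α-hydroxy acetal; the stereocentre is removed in step 4.

Step 4
Reactants: 7 methyl 2-hydroxy-3,3-dimethoxypropanoate
Product: 8 methyl 3,3-dimethoxy-2-oxopropanoate
Conditions: Dess–Martin periodinane, CH2Cl2, 25 °C
Reagents that add atoms: none
Why: Dess–Martin oxidation of a secondary α-hydroxy ester to the α-keto ester under neutral conditions that leave the acetal intact.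

Step 5
Reactants: 9 isopropyl propanoate
Product: 10 (E)-1-isopropoxy-1-(triethylsilyloxy)prop-1-ene
Conditions: LiN(i-Pr)2, THF, −78 °C; Et3SiCl
Reagents that add atoms: chlorotriethylsilane, CC[Si](Cl)(CC)CC
Why: Kinetic ester enolisation in THF and O-silylation give the silyl ketene acetal needed for the Mukaiyama aldol.

Step 6
Reactants: 8 methyl 3,3-dimethoxy-2-oxopropanoate; 10 (E)-1-isopropoxy-1-(triethylsilyloxy)prop-1-ene
Product: 11 4-isopropyl 1-methyl (2S,3R)-2-(dimethoxymethyl)-3-methyl-2-(triethylsilyloxy)butanedioate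
Conditions: Cu(OTf)2 (10 mol %), (R,R)-tert-butyl-bis(oxazoline) (11 mol %), CH2Cl2, −78 °C
Reagents that add atoms: none
Why: Evans-type catalytic enantioselective Mukaiyama aldol to an α-keto ester: the copper–bis(oxazoline) Lewis acid chelates the keto ester and exposes one ketone face, the open transition state gives the syn adduct (sets C8 and C17), and silyl transfer leaves the tertiary alcohol as its triethylsilyl ether.

Step 7
Reactants: 11 4-isopropyl 1-methyl (2S,3R)-2-(dimethoxymethyl)-3-methyl-2-(triethylsilyloxy)butanedioate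
Product: 12 isopropyl (2R,3R)-3-(dimethoxymethyl)-2-methyl-4-oxo-3-(triethylsilyloxy)butanoate
Conditions: i-Bu2AlH (1.05 equiv), CH2Cl2, −78 °C
Reagents that add atoms: none
Why: Half-reduction of the methyl ester activated by the α-silyloxy and acetal oxygens (stable tetrahedral aluminate at −78 °C) while the bulkier isopropyl ester is left, as in regioselective reductions of O-protected malate diesters; no stereocentre is touched.

Step 8
Reactants: 5 (R)-4-methyl-4-[1-(trimethylsilyl)vinyl]cyclopent-2-en-1-one; 12 isopropyl (2R,3R)-3-(dimethoxymethyl)-2-methyl-4-oxo-3-(triethylsilyloxy)butanoate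
Product: 13 silyl-protected α′-aldol adduct (cyclopentenone with the C9(OTBS)–C8(OTES)[CH(OMe)2]–C17H(Me)–CO2i-Pr chain at C10; C2/C9 trans; 9,10-anti)
Conditions: LiN(i-Pr)2, THF, −78 °C; 12; then TBSOTf, 2,6-lutidine, −78 → 0 °C
Reagents that add atoms: tert-butyldimethylsilyl trifluoromethanesulfonate, CC(C)(C)[Si](C)(C)OS(=O)(=O)C(F)(F)F
Why: The α′-lithium enolate (only enolisable site) adds to the non-enolisable aldehyde through a Zimmerman–Traxler chair: attack anti to the bulky 1-(trimethylsilyl)vinyl group sets C10 (C9 cis to Me-15), the cyclic E-enolate gives the 9,10-anti aldol (sets C9), and the aldolate is silylated in situ.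

Step 9
Reactants: 13 silyl-protected α′-aldol adduct
Product: 14 4-methyl-4-vinylcyclopentenone aldol adduct (C1 vinyl; side chain unchanged)
Conditions: CF3CO2H, CH2Cl2, 0 °C; NaHCO3
Reagents that add atoms: none
Why: Ipso-protodesilylation of the vinylsilane through the β-silyl cation removes the steric control element; the C7 acetal is deactivated towards ionisation by the adjacent quaternary silyloxy carbon.

Step 10
Reactants: 14 4-methyl-4-vinylcyclopentenone aldol adduct
Product: 16 tertiary α-ketol (C12 hydroxy and acetyl; acetyl cis to H-10), via enol ether adduct 15 (not isolated)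
Conditions: CH2=C(OEt)Li (from ethyl vinyl ether, t-BuLi), CeCl3, THF, −78 °C; then 0.5 M aq. oxalic acid, THF, 0 °C
Reagents that add atoms: 1-ethoxyvinyllithium, [Li]C(=C)OCC; water, O
Why: Organocerium 1,2-addition of the acetyl-anion equivalent to the enone carbonyl from the face opposite the C10 side chain sets C12, and mild enol-ether hydrolysis unveils the methyl ketone; cerium suppresses enolisation, conjugate addition and ester attack.

Step 11
Reactants: 16 tertiary α-ketol
Product: 18 ring-A enone 11-acetate (6-acetoxy-6-methylcyclohex-2-enone core; C1 vinyl), via ring-expanded ketol 17 (not isolated)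
Conditions: KN(SiMe3)2 (1.05 equiv), 18-crown-6, THF, −78 → −20 °C; then Ac2O, DMAP, 0 °C
Reagents that add atoms: acetic anhydride, CC(=O)OC(C)=O
Why: α-Ketol (acyloin) rearrangement with ring expansion: in the free potassium alkoxide the C=O lies anti to C–O−, so C10 migrates with retention from C12 to the acetyl carbon on the face that puts the new C11 oxygen on the H-10 side (sets C11); ring-strain relief and formation of the conjugated enone drive the equilibrium (vinyl migration would give a non-conjugated ketone), and the tertiary alkoxide is trapped as the acetate.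

Step 12
Reactants: 18 ring-A enone 11-acetate; 19 (E)-but-2-enal
Product: 20 (E)-enal (C1–CH=CH–CHO; C4 aldehyde)
Conditions: 19 (10 equiv), Hoveyda–Grubbs second-generation catalyst (10 mol %), CH2Cl2, 40 °C
Reagents that add atoms: none
Why: Olefin cross-metathesis of the terminal vinyl group with excess crotonaldehyde gives the E-enal (sets the C2=C3 geometry); the ring enone is inert.

Step 13
Reactants: 20 (E)-enal; 21 2-bromo-3,3-dimethoxyprop-1-ene
Product: 23 (4S)-4-acetoxy bis-acetal (C5 methylene with C6 dimethyl acetal), via C4 alcohol 22 (not isolated)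
Conditions: CrCl2 (4 equiv), NiCl2 (2 mol %), chiral oxazoline–sulfonamide ligand (Kishi type), Et3N, THF, 25 °C; then Ac2O, pyridine, DMAP
Reagents that add atoms: acetic anhydride, CC(=O)OC(C)=O
Why: Nozaki–Hiyama–Kishi coupling is chemoselective for the aldehyde over the ketone and esters, the chiral sulfonamide–chromium complex sets C4 by reagent control, and the chromium alkoxide is acetylated in situ.

Step 14
Reactants: 23 (4S)-4-acetoxy bis-acetal
Product: 24 2-substituted acrolein (C6 aldehyde; C7 acetal retained)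
Conditions: PPTS (0.2 equiv), acetone–H2O 10:1, 25 °C
Reagents that add atoms: water, O
Why: Chemoselective acetal hydrolysis: the 2-alkenyl acetal ionises to a conjugated oxocarbenium ion and reacts far faster than the C7 acetal, which is deactivated by the neighbouring quaternary silyloxy carbon.

Step 15
Reactants: 24 2-substituted acrolein
Product: 25 allylic gem-dichloride (C6HCl2 on the C5 methylene unit)
Conditions: (PhO)3P, Cl2, CH2Cl2, −78 °C; then 24, −78 → −20 °C
Reagents that add atoms: triphenyl phosphite dichloride, ClP(Cl)(Oc1ccccc1)(Oc1ccccc1)Oc1ccccc1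
Why: Deoxygenative gem-dichlorination of an aldehyde by triphenyl phosphite–chlorine at low temperature leaves the non-enolisable ring ketone alone; any 1,3-transposed dichloride would give the same allylchromium in step 17.

Step 16
Reactants: 25 allylic gem-dichloride
Product: 26 C7 aldehyde (gem-dichloride and silyl ethers intact)
Conditions: Et3SiOTf, 2,4,6-collidine, CH2Cl2, 0 °C; then H2O
Reagents that add atoms: water, O
Why: Fujioka-type non-hydrolytic acetal cleavage through the collidinium salt frees the aldehyde without aqueous acid, so the ionisable allylic dichloride, silyl ethers and acetates survive.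

Step 17
Reactants: 26 C7 aldehyde
Product: 29 macrocyclic chlorolactone (8-OTES; 9-OTBS), via allylchromium species 27 (not isolated), via hydroxy ester 28 (not isolated)
Conditions: CrCl2 (10 equiv), THF, 2 mM (slow addition of 26), 25 °C; aq. NH4Cl; then PPTS (cat.), benzene, 40 °C
Reagents that add atoms: none
Why: Proposed new method: intramolecular chromium-mediated γ-chloroallylation—two equivalents of CrCl2 reduce the allylic gem-dichloride to an α-chloroallylchromium that relaxes by 1,3-metallotropy to the (E)-γ-chloroallylchromium 27, which adds through a closed chair transition state to the C7 aldehyde (forms C6–C7, the ten-membered ring and the exo-methylene; anti C6-Cl/C7-O; aldehyde face by Felkin–Anh control with C8–OSiEt3 anti to the incoming carbon), after which the C7 hydroxyl lactonises onto the isopropyl ester; the closest known reactions are Nozaki–Hiyama allylation closures of ω-formyl allylic halides to ten-membered rings and Takai's anti-selective γ-alkoxyallylchromium additions.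

Step 18
Reactants: 29 macrocyclic chlorolactone
Product: 31 target CNP0159278.2, via diol 30 (not isolated)
Conditions: HF·pyridine, THF–pyridine, 0 → 25 °C; then Ac2O, pyridine, DMAP (cat.), 0 °C
Reagents that add atoms: acetic anhydride, CC(=O)OC(C)=O
Why: Fluoride cleaves both silyl ethers and the secondary C9 alcohol is acetylated chemoselectively, the hindered tertiary C8 alcohol being inert to Ac2O/pyridine.

**Compound list**

1 | 3-methylcyclopent-2-en-1-one | CC1=CC(=O)CC1 | starting material
2 | ethynyltrimethylsilane | C#C[Si](C)(C)C | starting material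
3 | diisobutyl[1-(trimethylsilyl)vinyl]aluminium | C=C([Si](C)(C)C)[Al](CC(C)C)CC(C)C | intermediate
4 | (S)-3-methyl-3-[1-(trimethylsilyl)vinyl]cyclopentan-1-one | C=C([Si](C)(C)C)[C@@]1(C)CCC(=O)C1 | intermediate
5 | (R)-4-methyl-4-[1-(trimethylsilyl)vinyl]cyclopent-2-en-1-one | C=C([Si](C)(C)C)[C@@]1(C)C=CC(=O)C1 | intermediate
6 | methyl (E)-3-methoxyprop-2-enoate | CO/C=C/C(=O)OC | starting material
7 | methyl 2-hydroxy-3,3-dimethoxypropanoate (racemic) | COC(OC)C(O)C(=O)OC | intermediate
8 | methyl 3,3-dimethoxy-2-oxopropanoate | COC(OC)C(=O)C(=O)OC | intermediate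
9 | isopropyl propanoate | CCC(=O)OC(C)C | starting material
10 | (E)-1-isopropoxy-1-(triethylsilyloxy)prop-1-ene | C/C=C(\OC(C)C)O[Si](CC)(CC)CC | intermediate
11 | 4-isopropyl 1-methyl (2S,3R)-2-(dimethoxymethyl)-3-methyl-2-(triethylsilyloxy)butanedioate | COC(=O)[C@](O[Si](CC)(CC)CC)([C@@H](C)C(=O)OC(C)C)C(OC)OC | intermediate
12 | isopropyl (2R,3R)-3-(dimethoxymethyl)-2-methyl-4-oxo-3-(triethylsilyloxy)butanoate | O=C[C@](O[Si](CC)(CC)CC)([C@@H](C)C(=O)OC(C)C)C(OC)OC | intermediate
13 | silyl-protected α′-aldol adduct: 4-methyl-4-[1-(trimethylsilyl)vinyl]cyclopent-2-enone bearing at C10 the chain C9H(OTBS)–C8(OTES)[CH(OMe)2]–C17H(Me)–CO2i-Pr; C2/C9 trans, 9,10-anti; C1, C8, C9, C10, C17 arranged as in the target | C=C([Si](C)(C)C)[C@@]1(C)C=CC(=O)[C@@H]1[C@@H](O[Si](C)(C)C(C)(C)C)[C@](O[Si](CC)(CC)CC)([C@@H](C)C(=O)OC(C)C)C(OC)OC | intermediate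
14 | protodesilylated adduct: as 13 with a vinyl group on C1 | C=C[C@@]1(C)C=CC(=O)[C@@H]1[C@@H](O[Si](C)(C)C(C)(C)C)[C@](O[Si](CC)(CC)CC)([C@@H](C)C(=O)OC(C)C)C(OC)OC | intermediate
15 | enol ether adduct: C12 tertiary alcohol bearing a 1-ethoxyvinyl group cis to H-10 | C=C[C@@]1(C)C=C[C@@](O)(C(=C)OCC)[C@@H]1[C@@H](O[Si](C)(C)C(C)(C)C)[C@](O[Si](CC)(CC)CC)([C@@H](C)C(=O)OC(C)C)C(OC)OC | intermediate
16 | tertiary α-ketol: 1-acetylcyclopent-2-en-1-ol, acetyl cis to H-10 and trans to the C9 chain | C=C[C@@]1(C)C=C[C@@](O)(C(C)=O)[C@@H]1[C@@H](O[Si](C)(C)C(C)(C)C)[C@](O[Si](CC)(CC)CC)([C@@H](C)C(=O)OC(C)C)C(OC)OC | intermediate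
17 | ring-expanded ketol: 6-hydroxy-6-methylcyclohex-2-enone (ring A), C11 hydroxyl cis to H-10 | C=C[C@@]1(C)C=CC(=O)[C@@](C)(O)[C@@H]1[C@@H](O[Si](C)(C)C(C)(C)C)[C@](O[Si](CC)(CC)CC)([C@@H](C)C(=O)OC(C)C)C(OC)OC | intermediate
18 | ring-A enone 11-acetate with C1 vinyl | C=C[C@@]1(C)C=CC(=O)[C@@](C)(OC(C)=O)[C@@H]1[C@@H](O[Si](C)(C)C(C)(C)C)[C@](O[Si](CC)(CC)CC)([C@@H](C)C(=O)OC(C)C)C(OC)OC | intermediate
19 | (E)-but-2-enal | C/C=C/C=O | starting material
20 | (E)-enal: C1–CH=CH–CHO (C4 aldehyde) | O=C/C=C/[C@@]1(C)C=CC(=O)[C@@](C)(OC(C)=O)[C@@H]1[C@@H](O[Si](C)(C)C(C)(C)C)[C@](O[Si](CC)(CC)CC)([C@@H](C)C(=O)OC(C)C)C(OC)OC | intermediate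
21 | 2-bromo-3,3-dimethoxyprop-1-ene | C=C(Br)C(OC)OC | starting material
22 | (4S)-C4 alcohol with C5 methylene and C6 dimethyl acetal | C=C(C(OC)OC)[C@@H](O)/C=C/[C@@]1(C)C=CC(=O)[C@@](C)(OC(C)=O)[C@@H]1[C@@H](O[Si](C)(C)C(C)(C)C)[C@](O[Si](CC)(CC)CC)([C@@H](C)C(=O)OC(C)C)C(OC)OC | intermediate
23 | (4S)-4-acetoxy bis-acetal | C=C(C(OC)OC)[C@@H](OC(C)=O)/C=C/[C@@]1(C)C=CC(=O)[C@@](C)(OC(C)=O)[C@@H]1[C@@H](O[Si](C)(C)C(C)(C)C)[C@](O[Si](CC)(CC)CC)([C@@H](C)C(=O)OC(C)C)C(OC)OC | intermediate
24 | 2-substituted acrolein (C6 aldehyde; C7 acetal) | C=C(C=O)[C@@H](OC(C)=O)/C=C/[C@@]1(C)C=CC(=O)[C@@](C)(OC(C)=O)[C@@H]1[C@@H](O[Si](C)(C)C(C)(C)C)[C@](O[Si](CC)(CC)CC)([C@@H](C)C(=O)OC(C)C)C(OC)OC | intermediate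
25 | allylic gem-dichloride (C6HCl2; C7 acetal) | C=C(C(Cl)Cl)[C@@H](OC(C)=O)/C=C/[C@@]1(C)C=CC(=O)[C@@](C)(OC(C)=O)[C@@H]1[C@@H](O[Si](C)(C)C(C)(C)C)[C@](O[Si](CC)(CC)CC)([C@@H](C)C(=O)OC(C)C)C(OC)OC | intermediate
26 | C7 aldehyde with allylic gem-dichloride | C=C(C(Cl)Cl)[C@@H](OC(C)=O)/C=C/[C@@]1(C)C=CC(=O)[C@@](C)(OC(C)=O)[C@@H]1[C@@H](O[Si](C)(C)C(C)(C)C)[C@](O[Si](CC)(CC)CC)([C@@H](C)C(=O)OC(C)C)C=O | intermediate
27 | (E)-γ-chloroallylchromium dichloride species (Cr on C16, Cl on C6 trans to CH2Cr) | Cl/C=C(/C[Cr](Cl)Cl)[C@@H](OC(C)=O)/C=C/[C@@]1(C)C=CC(=O)[C@@](C)(OC(C)=O)[C@@H]1[C@@H](O[Si](C)(C)C(C)(C)C)[C@](O[Si](CC)(CC)CC)([C@@H](C)C(=O)OC(C)C)C=O | intermediate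
28 | ten-membered hydroxy ester: (6S)-chloro, (7R)-hydroxy, C5 exo-methylene, isopropyl ester still open | C=C1[C@@H](OC(C)=O)/C=C/[C@@]2(C)C=CC(=O)[C@@](C)(OC(C)=O)[C@@H]2[C@@H](O[Si](C)(C)C(C)(C)C)[C@](O[Si](CC)(CC)CC)([C@@H](C)C(=O)OC(C)C)[C@@H](O)[C@H]1Cl | intermediate
29 | macrocyclic chlorolactone: target skeleton with 8-OTES and 9-OTBS | C=C1[C@@H](OC(C)=O)/C=C/[C@@]2(C)C=CC(=O)[C@@](C)(OC(C)=O)[C@@H]2[C@@H](O[Si](C)(C)C(C)(C)C)[C@]2(O[Si](CC)(CC)CC)[C@@H](C)C(=O)O[C@H]2[C@H]1Cl | intermediate
30 | 8,9-diol (9-deacetyl target) | C=C1[C@@H](OC(C)=O)/C=C/[C@@]2(C)C=CC(=O)[C@@](C)(OC(C)=O)[C@@H]2[C@@H](O)[C@]2(O)[C@@H](C)C(=O)O[C@H]2[C@H]1Cl | intermediate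
31 | CNP0159278.2: (1S,4S,6S,7R,8R,9R,10S,11S,17R)-4,9,11-triacetoxy-6-chloro-8-hydroxy-12-oxo-briara-2E,5(16),13-triene 19,7-lactone | C=C1[C@@H](OC(C)=O)/C=C/[C@@]2(C)C=CC(=O)[C@@](C)(OC(C)=O)[C@@H]2[C@@H](OC(C)=O)[C@]2(O)[C@@H](C)C(=O)O[C@H]2[C@H]1Cl | target

**Totals**

Total step count: 18. Longest linear sequence: 15 steps (steps 3, 4, 6–18).

**Steps most likely to fail, with fallbacks**

Step 11 (α-ketol ring expansion). The risks are competing vinyl migration, the wrong C11 epimer if the alkoxide reacts through a chelated conformer, and base epimerisation at C17. The fallback changes the way C11 is introduced but keeps a ring expansion. It sets out from 14. The cyclopentenone is homologated with Me3SiCHN2/AlMe3 (CH2Cl2, −78 °C; the sp3 carbon C10 migrates and the enone stays conjugated) to the ring-homologated cyclohex-2-enone F1. α′-Methylation (LiN(i-Pr)2, MeI, −78 °C) gives the 11-methyl ketone F2 as either epimer. Oxidation of its potassium enolate with 2-(phenylsulfonyl)-3-phenyloxaziridine delivers oxygen anti to the C10 side chain and gives ketol 17. Acetylation as in step 11 returns to the route at 18.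

Step 12 (cross-metathesis at a vinyl group on a quaternary carbon). The alkene is neopentylic and crowded, so catalyst turnover may be poor. The fallback sets out from 18. Selective ozonolysis of the vinyl group (O3, CH2Cl2–MeOH, −78 °C, Sudan red 7B end-point; Me2S; the electron-poor ring enone reacts more slowly) gives the C2 aldehyde F3. Wittig olefination with Ph3P=CHCHO (toluene, 80 °C) then gives the E-enal and returns to the route at 20.

Step 17 (the new chromium γ-chloroallylation ring closure). The uncertain points are the fate of the α-chloro organochromium, the E/Z equilibration that determines the C6/C7 relationship, and medium-ring closure against oligomerisation. The fallback uses only known reactions and sets out from 24. The C7 acetal is cleaved as in step 16 (Et3SiOTf, 2,4,6-collidine; H2O) to give the dialdehyde F4. The ring is closed by the known Takai-type pinacol cross-coupling of a 2-substituted acrolein with an aldehyde (CrCl2, Me3SiCl, THF, high dilution; then PPTS), which is reported to favour the syn diol for α-branched acroleins. After loss of the labile C6 silyl ether and lactonisation this gives the 6-epi-hydroxy lactone F5. Appel chlorination (PPh3, CCl4, 25 °C) with inversion at the allylic C6 returns to the route at 29.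

**Further compounds**

F1 | step 11 | ring-homologated cyclohex-2-enone (C11 methylene between C12 and C10; C1 vinyl; side chain as in 14) | C=C[C@@]1(C)C=CC(=O)C[C@@H]1[C@@H](O[Si](C)(C)C(C)(C)C)[C@](O[Si](CC)(CC)CC)([C@@H](C)C(=O)OC(C)C)C(OC)OC
F2 | step 11 | 11-methyl ketone (C11 epimers not defined) | C=C[C@@]1(C)C=CC(=O)C(C)[C@@H]1[C@@H](O[Si](C)(C)C(C)(C)C)[C@](O[Si](CC)(CC)CC)([C@@H](C)C(=O)OC(C)C)C(OC)OC
F3 | step 12 | C2 aldehyde (formyl group on C1 of 18 in place of vinyl) | O=C[C@@]1(C)C=CC(=O)[C@@](C)(OC(C)=O)[C@@H]1[C@@H](O[Si](C)(C)C(C)(C)C)[C@](O[Si](CC)(CC)CC)([C@@H](C)C(=O)OC(C)C)C(OC)OC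
F4 | step 17 | dialdehyde (C6 enal and free C7 aldehyde) | C=C(C=O)[C@@H](OC(C)=O)/C=C/[C@@]1(C)C=CC(=O)[C@@](C)(OC(C)=O)[C@@H]1[C@@H](O[Si](C)(C)C(C)(C)C)[C@](O[Si](CC)(CC)CC)([C@@H](C)C(=O)OC(C)C)C=O
F5 | step 17 | 6-epi-hydroxy lactone (C6 hydroxyl syn to the C7 oxygen in place of chlorine; 8-OTES; 9-OTBS) | C=C1[C@@H](OC(C)=O)/C=C/[C@@]2(C)C=CC(=O)[C@@](C)(OC(C)=O)[C@@H]2[C@@H](O[Si](C)(C)C(C)(C)C)[C@]2(O[Si](CC)(CC)CC)[C@@H](C)C(=O)O[C@H]2[C@@H]1O
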